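Maple, charged 4.29 times as strongly as oak, ended with less target, 13% of the charge against 22%.

| setting | oak | maple | epsilon | zeta | theta |
|---|---|---|---|---|---|
| substrate | 0.28 M | 1.2 M | 0.20 M | 0.40 M | 0.80 M |
| remark | run made earlier | run made earlier |  |  |  |
| time |  |  | 8.0 h | 8.0 h | 8.0 h |

| run | time / h | target / % | substrate / % |
|---|---|---|---|
| oak | 0.417 | 3 | 80 |
| oak | 1.33 | 10 | 48 |
| oak | 2.50 | 11 | 30 |
| oak | 3.00 | 14 | 28 |
| oak | 5.00 | 18 | 13 |
| oak | 6.00 | 21 | 10 |
| oak | 8.00 | 22 | 8 |
| maple | 1.00 | 6 | 35 |
| maple | 2.50 | 9 | 13 |
| maple | 3.00 | 11 | 13 |
| maple | 5.00 | 12 | 5 |
| maple | 6.00 | 7 | 1 |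
| maple | 8.00 | 13 | 0 |

(readings scatter by 1.5 percentage points)

- "hardly changes" means that all values lie within two and a half points (for a concentration: within two and a half percent of the largest)

- amount of target at the end, in percent of the substrate charged for epsilon, zeta, theta, in this order
- the course of these numbers from the first flask to the last (hardly changes / falls, then rises / rises all the way / falls all the way / rises, then falls)

1. My rule: maple also lost substrate faster early on, with 35% left at 1.00 h against 48% in oak at 1.33 h. So I took a loss that grows with concentration, and let the inverse of the target fraction rise in a straight line with charge.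

2. Time: oak gained 1 percentage point from 6.00 h to 8.00 h, against a scatter of 1.5 points. So late in oak the gain with time stayed within what a reading scatters.

3. End readings: a shift of that kind carried through to the row. Taking oak's neighbouring reading 21% moved epsilon by 1.2 points. Taking maple's 12% moved theta by 0.86 points.

4. The numbers: the line through both end readings gave a dilute yield, my reading of the selectivity at vanishing charge, of 27.9%. It also gave the crowding charge 1.05 M, the charge at which, on that line, the target fraction is half of the dilute yield. I expected 23.4%, 20.2% and 15.8%.

5. The forecast gave 24%, 19.5% and 15%, falls all the way, noting that “Target formed per substrate consumed rises as substrate falls”; it stood above mine for epsilon and below mine for zeta and theta.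

6. The flasks gave 22.7%, 18.5% and 14.0%: falls all the way.

    substrate → target (k = 0.00160 min⁻¹)
    substrate → side product (k = 0.00310 min⁻¹)
    2 substrate → homo dimer (k = 0.0100 L mol⁻¹ min⁻¹)

Epsilon stood at 0.191 of the crowding charge and kept 81.4% of my dilute yield, while theta stood at 0.763 of it and kept 50.2%. In a simulated theta run without the step joining substrate pairs into homo dimer, target reached 30.5% instead of 14.0%, the larger of the two effects tested there. Without that step, the change from epsilon to theta went from −8.7 points to 0 points.

The runs were computed on assumed constants; the scatter is artificial.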